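**Strategy**

The hindered aryl ester is never made by acylation: ring C (the benzoate ring) is built around an ester that already exists. The route exploits the fact that C1 (ester-bearing), C6 (side-chain-bearing) and the carboxyl carbon of ring C map onto an alk-2-ynoate, while C2–C5, with the oxygens at C2 and C4, map onto a 1,3-dioxygenated diene. The linear ynoate of the fragment A–B alcohol carries the side-chain ketone as a dithiane and all hydroxyls as silyl ethers. Heating it with the dimedone-derived bis(silyloxy)diene closes ring C by [4+2] addition and loss of 2-methylpropene in one operation. Dithiane hydrolysis and global desilylation finish the synthesis.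

Key step: step 13

**Remarks**

- (a) TBS = tert-butyldimethylsilyl, TMS = trimethylsilyl. Ring C is numbered C1 (ester-bearing) to C6 (side-chain-bearing).
- (b) Assumption: 2-(tert-butyldimethylsilyl)-1,3-dithiane, 3-bromo-1-(trimethylsilyl)prop-1-yne and benzyl 2,2,2-trichloroacetimidate are purchased.
- (c) All three stereocentres of the target are R and all are bought, not made. The carbinol centres of fragment A and of the side chain are C2 of (R)-propylene oxide, opened at CH2. The 3-acyloxybutanoate centre comes from methyl (R)-3-hydroxybutanoate.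
- (d) The dithiane carbon is joined to the epoxide first and to the propargyl unit second. No strong base therefore meets a propargylated dithiane, whose propargylic carbanion could expel thiolate. The silyl shift of that step also installs the side-chain TBS ether.
- (e) The two aryl TMS ethers formed in the key step are cleaved on purpose in its work-up, because they would not survive chromatography.

**Route**

Step 1
Reactants: 1 5-bromoresorcinol
Product: 2 1-bromo-3,5-bis(tert-butyldimethylsilyloxy)benzene
Conditions: TBSCl (2.4 equiv), imidazole (5 equiv), DMF, 23 °C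
Reagents that add atoms: tert-butyldimethylsilyl chloride, CC(C)(C)[Si](C)(C)Cl
Why: Imidazole-promoted O-silylation (silyl ether formation) of both phenols should be complete and leaves the aryl bromide untouched.

Step 2
Reactants: 2 1-bromo-3,5-bis(tert-butyldimethylsilyloxy)benzene; 3 (R)-propylene oxide
Product: 6 (R)-1-[3,5-bis(tert-butyldimethylsilyloxy)phenyl]propan-2-ol, via arylmagnesium bromide 4 (not isolated), via bromomagnesium alkoxide 5 (not isolated)
Conditions: Mg, THF, reflux; then CuI (10 mol %), 3, THF, −30 → 0 °C; H2O quench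
Reagents that add atoms: none
Why: Grignard formation followed by CuI-catalysed SN2 opening of the epoxide at its unhindered CH2 should give the homobenzylic alcohol; the stereocentre is the untouched C2 of the epoxide and stays R.

Step 3
Reactants: 7 methyl (R)-3-hydroxybutanoate
Product: 8 methyl (R)-3-(benzyloxy)butanoate
Conditions: benzyl 2,2,2-trichloroacetimidate (1.5 equiv), TfOH (5 mol %), CH2Cl2/cyclohexane, 0 → 23 °C
Reagents that add atoms: benzyl 2,2,2-trichloroacetimidate, N=C(OCc1ccccc1)C(Cl)(Cl)Cl
Why: Acid-catalysed O-benzylation with a trichloroacetimidate avoids base, so neither retro-aldol cleavage nor elimination of the β-hydroxy ester is expected, and the stereocentre is not a reacting atom.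

Step 4
Reactants: 8 methyl (R)-3-(benzyloxy)butanoate
Product: 10 (R)-3-(benzyloxy)butanoic acid, via lithium carboxylate 9 (not isolated)
Conditions: LiOH·H2O (1.5 equiv), THF/H2O 3:1, 0 → 23 °C; then 1 M HCl to pH 3
Reagents that add atoms: lithium hydroxide, [Li+].[OH-]
Why: Ester saponification at low temperature should be clean because a β-benzyloxy group is a poor leaving group for E1cB loss, and the stereocentre is not touched.

Step 5
Reactants: 6 (R)-1-[3,5-bis(tert-butyldimethylsilyloxy)phenyl]propan-2-ol; 10 (R)-3-(benzyloxy)butanoic acid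
Product: 11 (R)-1-[3,5-bis(tert-butyldimethylsilyloxy)phenyl]propan-2-yl (R)-3-(benzyloxy)butanoate
Conditions: DCC (1.3 equiv), DMAP (10 mol %), CH2Cl2, 0 → 23 °C
Reagents that add atoms: none
Why: Steglich esterification of a secondary alcohol with an unhindered acid forms the acyl–oxygen bond only, so both stereocentres are retained.

Step 6
Reactants: 11 (R)-1-[3,5-bis(tert-butyldimethylsilyloxy)phenyl]propan-2-yl (R)-3-(benzyloxy)butanoate
Product: 12 (R)-1-[3,5-bis(tert-butyldimethylsilyloxy)phenyl]propan-2-yl (R)-3-hydroxybutanoate (fragment A–B alcohol)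
Conditions: H2 (1 atm), Pd/C (10 wt %), EtOAc, 23 °C
Reagents that add atoms: none
Why: Hydrogenolysis of the benzyl ether under neutral conditions should spare the aryl silyl ethers, the ester and the homobenzylic (not benzylic) C–O bond.

Step 7
Reactants: 13 2-(tert-butyldimethylsilyl)-1,3-dithiane; 3 (R)-propylene oxide; 14 3-bromo-1-(trimethylsilyl)prop-1-yne
Product: 18 2-[(R)-2-(tert-butyldimethylsilyloxy)propyl]-2-[3-(trimethylsilyl)prop-2-yn-1-yl]-1,3-dithiane, via lithiated silyl dithiane 15 (not isolated), via lithium alkoxide 16 (not isolated), via rearranged lithiodithiane 17 (not isolated)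
Conditions: t-BuLi (1.05 equiv), Et2O, −78 → −45 °C; 3, −78 → −25 °C; then 14 (1.2 equiv), HMPA/THF, −78 → 0 °C
Reagents that add atoms: none
Why: This is an anion-relay linchpin coupling: the lithiated silyl dithiane opens the epoxide at CH2, HMPA then triggers a 1,4-Brook shift of silicon from carbon to the new alkoxide (which protects the alcohol and regenerates a dithiane carbanion), and that carbanion is alkylated by the propargylic bromide in an SN2 step; the carbinol centre is the untouched epoxide C2 (R).

Step 8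
Reactants: 18 2-[(R)-2-(tert-butyldimethylsilyloxy)propyl]-2-[3-(trimethylsilyl)prop-2-yn-1-yl]-1,3-dithiane
Product: 19 2-[(R)-2-(tert-butyldimethylsilyloxy)propyl]-2-(prop-2-yn-1-yl)-1,3-dithiane
Conditions: K2CO3 (cat.), MeOH, 23 °C
Reagents that add atoms: none
Why: Base-catalysed methanolysis of the alkynyl C–Si bond (protodesilylation) should leave the alkyl TBS ether and the dithiane untouched.

Step 9
Reactants: 19 2-[(R)-2-(tert-butyldimethylsilyloxy)propyl]-2-(prop-2-yn-1-yl)-1,3-dithiane
Product: 22 4-{2-[(R)-2-(tert-butyldimethylsilyloxy)propyl]-1,3-dithian-2-yl}but-2-ynoic acid, via lithium acetylide 20 (not isolated), via lithium ynoate 21 (not isolated)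
Conditions: n-BuLi (1.05 equiv), THF, −78 °C; CO2 (g), −78 → 0 °C; then cold 0.5 M HCl to pH 3
Reagents that add atoms: carbon dioxide, O=C=O
Why: The terminal alkyne is the only acidic C–H (the dithiane carbon is quaternary), so deprotonation and carboxylation of the acetylide should give the alk-2-ynoic acid directly.

Step 10
Reactants: 22 4-{2-[(R)-2-(tert-butyldimethylsilyloxy)propyl]-1,3-dithian-2-yl}but-2-ynoic acid; 12 fragment A–B alcohol
Product: 23 (R)-4-{[(R)-1-(3,5-bis(tert-butyldimethylsilyloxy)phenyl)propan-2-yl]oxy}-4-oxobutan-2-yl 4-{2-[(R)-2-(tert-butyldimethylsilyloxy)propyl]-1,3-dithian-2-yl}but-2-ynoate (fragment A–B ynoate)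
Conditions: DCC (1.2 equiv), DMAP (5 mol %), CH2Cl2, −20 → 0 °C
Reagents that add atoms: none
Why: Steglich esterification at an unhindered sp-substituted acyl carbon should acylate the secondary β-hydroxy ester without forcing, with little DMAP and low temperature to suppress conjugate addition to the ynoate, and with retention at the carbinol carbon.

Step 11
Reactants: 24 dimedone
Product: 25 5,5-dimethyl-3-(trimethylsilyloxy)cyclohex-2-en-1-one
Conditions: HMDS (0.6 equiv), imidazole (cat.), toluene, reflux
Reagents that add atoms: hexamethyldisilazane, C[Si](C)(C)N[Si](C)(C)C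
Why: O-Silylation of the enol form of the 1,3-dione should give the vinylogous silyl ester, with ammonia as the only by-product.

Step 12
Reactants: 25 5,5-dimethyl-3-(trimethylsilyloxy)cyclohex-2-en-1-one
Product: 27 5,5-dimethyl-1,3-bis(trimethylsilyloxy)cyclohexa-1,3-diene, via lithium dienolate 26 (not isolated)
Conditions: LDA (1.1 equiv), THF, −78 °C; TMSCl (1.2 equiv), −78 → 0 °C; non-aqueous work-up, distillation
Reagents that add atoms: chlorotrimethylsilane, C[Si](C)(C)Cl
Why: Kinetic deprotonation at the CH2 next to the carbonyl gives the cross-conjugated dienolate, and O-silylation (silyl enol ether formation) should give the 1,3-bis(silyloxy)diene.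

Step 13
Reactants: 23 fragment A–B ynoate; 27 5,5-dimethyl-1,3-bis(trimethylsilyloxy)cyclohexa-1,3-diene
Product: 30 (R)-4-{[(R)-1-(3,5-bis(tert-butyldimethylsilyloxy)phenyl)propan-2-yl]oxy}-4-oxobutan-2-yl 2,4-dihydroxy-6-({2-[(R)-2-(tert-butyldimethylsilyloxy)propyl]-1,3-dithian-2-yl}methyl)benzoate, via bicyclooctadiene adduct 28 (not isolated), via bis(trimethylsilyl) benzoate 29 (not isolated)
Conditions: 27 (5 equiv), neat, sealed tube, Ar, 140 °C; then MeOH, silica gel, 23 °C
Reagents that add atoms: none
Why: The electron-rich, s-cis-locked diene 27 adds across the electron-poor triple bond of 23 in a concerted, thermally allowed [4+2] cycloaddition that forms C1–C2 and C5–C6 of ring C and gives bicyclo[2.2.2]octadiene 28, whose CH2–CMe2 bridge then leaves as 2-methylpropene in a retro-[4+2] step driven by aromatisation (the Alder–Rickert sequence, the established way from 1,3-bis(silyloxy)cyclohexadienes and alkynoates to resorcylates). Ring C is thus closed as a six-membered carbocycle by intermolecular cycloaddition, both ring bonds forming suprafacially in one pericyclic event, after which the two-carbon bridge is excised. No stereocentre is created that survives: the two bridgehead centres of 28 form without control and vanish on aromatisation, and the three existing centres lie away from any site that reacts under neutral heating. The selectivity needed is regiochemical; both silyloxy groups push the largest HOMO coefficient onto the unsubstituted diene terminus, which bonds to the ynoate β-carbon, so the oxygen-bearing terminus joins the α-carbon and the product has oxygen at C2 and C4 and the side chain at C6. Dithiane, TBS ethers and both esters are inert to neutral heat, and methanol on silica afterwards should cleave only the two labile aryl TMS ethers of 29.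

Step 14
Reactants: 30 dithiane-protected resorcylate diester
Product: 31 (R)-4-{[(R)-1-(3,5-bis(tert-butyldimethylsilyloxy)phenyl)propan-2-yl]oxy}-4-oxobutan-2-yl 2,4-dihydroxy-6-[(R)-4-(tert-butyldimethylsilyloxy)-2-oxopentyl]benzoate
Conditions: MeI (20 equiv), CaCO3 (10 equiv), MeCN/H2O 9:1, 45 °C
Reagents that add atoms: water, O
Why: In this alkylative thioacetal hydrolysis, S-methylation turns sulfur into a leaving group, water delivers the carbonyl oxygen and CaCO3 keeps the medium neutral, so the 3-acyloxybutanoate and the silyl ethers should survive; the side-chain stereocentre is β to the new carbonyl and cannot epimerise by enolisation.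

Step 15
Reactants: 31 tris-TBS ketone
Product: 32 Hansforester K, (R)-4-{[(R)-1-(3,5-dihydroxyphenyl)propan-2-yl]oxy}-4-oxobutan-2-yl 2,4-dihydroxy-6-[(R)-4-hydroxy-2-oxopentyl]benzoate
Conditions: HF·pyridine, pyridine, THF, 0 → 23 °C
Reagents that add atoms: none
Why: Fluoride-mediated desilylation under buffered, non-basic conditions should remove the two aryl and the one alkyl TBS ether while sparing both esters, and it avoids base-induced elimination of the 3-acyloxybutanoate or dehydration of the β-hydroxy ketone.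

**Compound list**

1 | 5-bromoresorcinol | Oc1cc(Br)cc(O)c1 | starting material
2 | 1-bromo-3,5-bis(tert-butyldimethylsilyloxy)benzene | Brc1cc(O[Si](C)(C)C(C)(C)C)cc(O[Si](C)(C)C(C)(C)C)c1 | intermediate
3 | (R)-propylene oxide | C[C@@H]1CO1 | starting material
4 | [3,5-bis(tert-butyldimethylsilyloxy)phenyl]magnesium bromide | Br[Mg]c1cc(O[Si](C)(C)C(C)(C)C)cc(O[Si](C)(C)C(C)(C)C)c1 | intermediate (not isolated)
5 | bromomagnesium (R)-1-[3,5-bis(tert-butyldimethylsilyloxy)phenyl]propan-2-olate | C[C@H](Cc1cc(O[Si](C)(C)C(C)(C)C)cc(O[Si](C)(C)C(C)(C)C)c1)O[Mg]Br | intermediate (not isolated)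
6 | (R)-1-[3,5-bis(tert-butyldimethylsilyloxy)phenyl]propan-2-ol | C[C@H](Cc1cc(O[Si](C)(C)C(C)(C)C)cc(O[Si](C)(C)C(C)(C)C)c1)O | intermediate
7 | methyl (R)-3-hydroxybutanoate | C[C@@H](O)CC(=O)OC | starting material
8 | methyl (R)-3-(benzyloxy)butanoate | C[C@@H](OCc1ccccc1)CC(=O)OC | intermediate
9 | lithium (R)-3-(benzyloxy)butanoate | [Li+].[O-]C(=O)C[C@@H](C)OCc1ccccc1 | intermediate (not isolated)
10 | (R)-3-(benzyloxy)butanoic acid | OC(=O)C[C@@H](C)OCc1ccccc1 | intermediate
11 | (R)-1-[3,5-bis(tert-butyldimethylsilyloxy)phenyl]propan-2-yl (R)-3-(benzyloxy)butanoate | C[C@H](Cc1cc(O[Si](C)(C)C(C)(C)C)cc(O[Si](C)(C)C(C)(C)C)c1)OC(=O)C[C@@H](C)OCc1ccccc1 | intermediate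
12 | (R)-1-[3,5-bis(tert-butyldimethylsilyloxy)phenyl]propan-2-yl (R)-3-hydroxybutanoate (fragment A–B alcohol) | C[C@H](Cc1cc(O[Si](C)(C)C(C)(C)C)cc(O[Si](C)(C)C(C)(C)C)c1)OC(=O)C[C@@H](C)O | intermediate
13 | 2-(tert-butyldimethylsilyl)-1,3-dithiane | CC(C)(C)[Si](C)(C)C1SCCCS1 | starting material
14 | 3-bromo-1-(trimethylsilyl)prop-1-yne | C[Si](C)(C)C#CCBr | starting material
15 | 2-lithio-2-(tert-butyldimethylsilyl)-1,3-dithiane | CC(C)(C)[Si](C)(C)C1([Li])SCCCS1 | intermediate (not isolated)
16 | lithium (R)-1-[2-(tert-butyldimethylsilyl)-1,3-dithian-2-yl]propan-2-olate | CC(C)(C)[Si](C)(C)C1(C[C@@H](C)O[Li])SCCCS1 | intermediate (not isolated)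
17 | 2-lithio-2-[(R)-2-(tert-butyldimethylsilyloxy)propyl]-1,3-dithiane | [Li]C1(C[C@@H](C)O[Si](C)(C)C(C)(C)C)SCCCS1 | intermediate (not isolated)
18 | 2-[(R)-2-(tert-butyldimethylsilyloxy)propyl]-2-[3-(trimethylsilyl)prop-2-yn-1-yl]-1,3-dithiane | C[Si](C)(C)C#CCC1(C[C@@H](C)O[Si](C)(C)C(C)(C)C)SCCCS1 | intermediate
19 | 2-[(R)-2-(tert-butyldimethylsilyloxy)propyl]-2-(prop-2-yn-1-yl)-1,3-dithiane | C#CCC1(C[C@@H](C)O[Si](C)(C)C(C)(C)C)SCCCS1 | intermediate
20 | lithium acetylide of 19 | [Li]C#CCC1(C[C@@H](C)O[Si](C)(C)C(C)(C)C)SCCCS1 | intermediate (not isolated)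
21 | lithium 4-{2-[(R)-2-(tert-butyldimethylsilyloxy)propyl]-1,3-dithian-2-yl}but-2-ynoate | [Li+].[O-]C(=O)C#CCC1(C[C@@H](C)O[Si](C)(C)C(C)(C)C)SCCCS1 | intermediate (not isolated)
22 | 4-{2-[(R)-2-(tert-butyldimethylsilyloxy)propyl]-1,3-dithian-2-yl}but-2-ynoic acid | OC(=O)C#CCC1(C[C@@H](C)O[Si](C)(C)C(C)(C)C)SCCCS1 | intermediate
23 | fragment A–B ynoate: ester of acid 22 with the hydroxyl of 12 | C[C@H](Cc1cc(O[Si](C)(C)C(C)(C)C)cc(O[Si](C)(C)C(C)(C)C)c1)OC(=O)C[C@@H](C)OC(=O)C#CCC1(C[C@@H](C)O[Si](C)(C)C(C)(C)C)SCCCS1 | intermediate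
24 | dimedone | CC1(C)CC(=O)CC(=O)C1 | starting material
25 | 5,5-dimethyl-3-(trimethylsilyloxy)cyclohex-2-en-1-one | CC1(C)CC(=O)C=C(O[Si](C)(C)C)C1 | intermediate
26 | lithium 3,3-dimethyl-5-(trimethylsilyloxy)cyclohexa-1,5-dien-1-olate | [Li]OC1=CC(C)(C)CC(O[Si](C)(C)C)=C1 | intermediate (not isolated)
27 | 5,5-dimethyl-1,3-bis(trimethylsilyloxy)cyclohexa-1,3-diene | CC1(C)CC(O[Si](C)(C)C)=CC(O[Si](C)(C)C)=C1 | intermediate
28 | 8,8-dimethyl-1,5-bis(trimethylsilyloxy)bicyclo[2.2.2]octa-2,5-diene-2-carboxylate of alcohol 12, with the dithianylmethyl side chain at C3 (both bridgehead configurations) | C[C@H](Cc1cc(O[Si](C)(C)C(C)(C)C)cc(O[Si](C)(C)C(C)(C)C)c1)OC(=O)C[C@@H](C)OC(=O)C1=C(CC3(C[C@@H](C)O[Si](C)(C)C(C)(C)C)SCCCS3)C2C(C)(C)CC1(O[Si](C)(C)C)C=C2O[Si](C)(C)C | intermediate (not isolated)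
29 | protected diester with ring C as its 2,4-bis(trimethylsilyl) ether | C[C@H](Cc1cc(O[Si](C)(C)C(C)(C)C)cc(O[Si](C)(C)C(C)(C)C)c1)OC(=O)C[C@@H](C)OC(=O)c1c(O[Si](C)(C)C)cc(O[Si](C)(C)C)cc1CC1(C[C@@H](C)O[Si](C)(C)C(C)(C)C)SCCCS1 | intermediate (not isolated)
30 | diester with ring C as the free 2,4-dihydroxybenzoate, side-chain ketone as dithiane | C[C@H](Cc1cc(O[Si](C)(C)C(C)(C)C)cc(O[Si](C)(C)C(C)(C)C)c1)OC(=O)C[C@@H](C)OC(=O)c1c(O)cc(O)cc1CC1(C[C@@H](C)O[Si](C)(C)C(C)(C)C)SCCCS1 | intermediate
31 | tris-TBS ketone: 2,4-dihydroxy-6-[(R)-4-(tert-butyldimethylsilyloxy)-2-oxopentyl]benzoate of alcohol 12 | C[C@H](Cc1cc(O[Si](C)(C)C(C)(C)C)cc(O[Si](C)(C)C(C)(C)C)c1)OC(=O)C[C@@H](C)OC(=O)c1c(O)cc(O)cc1CC(=O)C[C@@H](C)O[Si](C)(C)C(C)(C)C | intermediate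
32 | Hansforester K | C[C@H](Cc1cc(O)cc(O)c1)OC(=O)C[C@@H](C)OC(=O)c1c(O)cc(O)cc1CC(=O)C[C@@H](C)O | target

**Step count and risk**

Total step count: 15. Longest linear sequence: 8 steps (steps 3, 4, 5, 6, 10, 13, 14, 15, from methyl (R)-3-hydroxybutanoate; equally steps 1, 2, 5, 6, 10, 13, 14, 15 from 5-bromoresorcinol).

Steps most likely to fail:

1. Step 13. The β-carbon of the ynoate carries a neopentyl-type substituent, so the cycloaddition may be slow. Prolonged heating could then let thermal erosion of the elaborate diester and consumption of the diene by adventitious hydrolysis compete with ring formation. Fallback: set out from acid 22 and ester 7 and build ring C on a small, robust ynoate, joining fragment A at the end. Steglich coupling of 22 with 7 (DCC, DMAP cat., CH2Cl2, 0 °C) would give methyl (R)-3-({4-[2-((R)-2-(tert-butyldimethylsilyloxy)propyl)-1,3-dithian-2-yl]but-2-ynoyl}oxy)butanoate F1. This compound tolerates a large excess of diene 27 at 150–160 °C and should pass through the bicyclooctadiene adduct F2 and the bis(trimethylsilyl) benzoate F3 (neither isolated) to the methyl ester resorcylate F4 after methanol on silica. Me3SnOH (1,2-dichloroethane, 70 °C) should cleave only the unhindered aliphatic methyl ester, without base-induced elimination, to give the butanoic acid F5. Separately, Grignard reagent 4 and commercial (S)-propylene oxide under the conditions of step 2 would give (S)-1-[3,5-bis(tert-butyldimethylsilyloxy)phenyl]propan-2-ol F6. Mitsunobu esterification of F5 with one equivalent of F6 (PPh3, DIAD, THF, 0 °C) uses the carboxylic acid, the strongest acid present, as the nucleophile and inverts the carbinol carbon from S to R. It comes back to the route at compound 30, and steps 14 and 15 follow unchanged.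

2. Step 14. Hydrolysis of the doubly neopentyl thioacetal may be slow. The acidic ring C phenols could then be O-methylated by the excess methyl iodide, or the liberated benzyl ketone could enol-lactonise onto the ortho ester with expulsion of the fragment A–B alcohol. Fallback: set out from 30 and cap ring C before a fast thiophilic-metal hydrolysis. TBSOTf and 2,6-lutidine (CH2Cl2, −78 → 0 °C) would give the ring C bis-TBS dithiane F7. Hg(ClO4)2 with CaCO3 in THF/H2O at 0 °C (divalent mercury, reaction time of minutes) should give the fully silylated ketone F8. HF·pyridine under the conditions of step 15 then removes all five silyl ethers and comes back to the route at the target 32.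

3. Step 7. The silyl migration may be mistimed. If the 1,4-Brook shift begins before the epoxide is consumed, the rearranged carbanion opens a second epoxide; if it is incomplete, alkoxide 16 is carried through as the C-silyl alcohol or is O-alkylated. Fallback: separate the three events, setting out from epoxide 3 and commercial 1,3-dithiane. n-BuLi (THF, −30 °C) followed by 3 would give (R)-1-(1,3-dithian-2-yl)propan-2-ol F9. TBSCl and imidazole in DMF would give 2-[(R)-2-(tert-butyldimethylsilyloxy)propyl]-1,3-dithiane F10. Deprotonation of F10 with t-BuLi in THF/HMPA at −78 °C generates lithiodithiane 17 directly, so the fallback comes back to the route at compound 17, which is alkylated with 14 to give 18 as in step 7.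

**Further compounds**

F1 | step 13 | methyl (R)-3-({4-[2-((R)-2-(tert-butyldimethylsilyloxy)propyl)-1,3-dithian-2-yl]but-2-ynoyl}oxy)butanoate | COC(=O)C[C@@H](C)OC(=O)C#CCC1(C[C@@H](C)O[Si](C)(C)C(C)(C)C)SCCCS1
F2 | step 13 | bicyclo[2.2.2]octa-2,5-diene adduct of F1 and 27 (both bridgehead configurations) | COC(=O)C[C@@H](C)OC(=O)C1=C(CC3(C[C@@H](C)O[Si](C)(C)C(C)(C)C)SCCCS3)C2C(C)(C)CC1(O[Si](C)(C)C)C=C2O[Si](C)(C)C
F3 | step 13 | methyl (R)-3-{[2,4-bis(trimethylsilyloxy)-6-({2-[(R)-2-(tert-butyldimethylsilyloxy)propyl]-1,3-dithian-2-yl}methyl)benzoyl]oxy}butanoate | COC(=O)C[C@@H](C)OC(=O)c1c(O[Si](C)(C)C)cc(O[Si](C)(C)C)cc1CC1(C[C@@H](C)O[Si](C)(C)C(C)(C)C)SCCCS1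
F4 | step 13 | methyl (R)-3-{[2,4-dihydroxy-6-({2-[(R)-2-(tert-butyldimethylsilyloxy)propyl]-1,3-dithian-2-yl}methyl)benzoyl]oxy}butanoate | COC(=O)C[C@@H](C)OC(=O)c1c(O)cc(O)cc1CC1(C[C@@H](C)O[Si](C)(C)C(C)(C)C)SCCCS1
F5 | step 13 | (R)-3-{[2,4-dihydroxy-6-({2-[(R)-2-(tert-butyldimethylsilyloxy)propyl]-1,3-dithian-2-yl}methyl)benzoyl]oxy}butanoic acid | OC(=O)C[C@@H](C)OC(=O)c1c(O)cc(O)cc1CC1(C[C@@H](C)O[Si](C)(C)C(C)(C)C)SCCCS1
F6 | step 13 | (S)-1-[3,5-bis(tert-butyldimethylsilyloxy)phenyl]propan-2-ol | C[C@@H](Cc1cc(O[Si](C)(C)C(C)(C)C)cc(O[Si](C)(C)C(C)(C)C)c1)O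
F7 | step 14 | ring C 2,4-bis(tert-butyldimethylsilyl) ether of 30 | C[C@H](Cc1cc(O[Si](C)(C)C(C)(C)C)cc(O[Si](C)(C)C(C)(C)C)c1)OC(=O)C[C@@H](C)OC(=O)c1c(O[Si](C)(C)C(C)(C)C)cc(O[Si](C)(C)C(C)(C)C)cc1CC1(C[C@@H](C)O[Si](C)(C)C(C)(C)C)SCCCS1
F8 | step 14 | pentakis-TBS ketone: 2,4-bis(tert-butyldimethylsilyloxy)-6-[(R)-4-(tert-butyldimethylsilyloxy)-2-oxopentyl]benzoate of alcohol 12 | C[C@H](Cc1cc(O[Si](C)(C)C(C)(C)C)cc(O[Si](C)(C)C(C)(C)C)c1)OC(=O)C[C@@H](C)OC(=O)c1c(O[Si](C)(C)C(C)(C)C)cc(O[Si](C)(C)C(C)(C)C)cc1CC(=O)C[C@@H](C)O[Si](C)(C)C(C)(C)C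
F9 | step 7 | (R)-1-(1,3-dithian-2-yl)propan-2-ol | C1(C[C@@H](C)O)SCCCS1
F10 | step 7 | 2-[(R)-2-(tert-butyldimethylsilyloxy)propyl]-1,3-dithiane | C1(C[C@@H](C)O[Si](C)(C)C(C)(C)C)SCCCS1
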